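## Retrosynthetic overview

1. Target ⇒ a monocyclic, dearomatised acylphloroglucinol in which the quaternary carbon carries methyl and a 2-prenyl-prenyl (isolavandulyl) group. The last step closes ring B (C1–C8) and creates C7–H in one proton-initiated enol–ene (cation–olefin) cycloisomerisation; C1 captures the tertiary C8 cation, as in the presumed biosynthesis.
2. The prenyl group is already on C7, so the initiating electrophile is a proton from the substrate's own enol, not a prenyl cation (which the enol carbons would intercept).
3. Monocycle ⇒ aromatic 3-methyl-5-prenyl acylphloroglucinol + a tertiary allylic carbonate; a Pd-catalysed asymmetric allylic dearomatisation sets the only pre-cyclisation stereocentre (C5).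
4. Aromatic part ⇒ 2-methylphloroglucinol + isobutyryl chloride + prenyl bromide; carbonate ⇒ 2,3-dibromopropene + 2-methylprop-1-enylmagnesium bromide + acetone + methyl chloroformate.
5. Ring order: ring A is the purchased phloroglucinol ring (dearomatised in the allylation); ring B of the bicyclo[3.3.1]nonane is formed last, creating C1 and C7.

Assumption: 2-methylphloroglucinol is bought; enolised triketones are drawn and named as one tautomer, and stereodescriptors refer to the tautomers drawn.

## Route

Step 1
Reactants: 1 2-methylbenzene-1,3,5-triol (2-methylphloroglucinol); 2 2-methylpropanoyl chloride (isobutyryl chloride)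
Product: 3 2-methyl-1-(2,4,6-trihydroxy-3-methylphenyl)propan-1-one
Conditions: AlCl3 (3.5 equiv), PhNO2, 65 °C
Reagents that add atoms: none
Why: Friedel–Crafts acylation of the electron-rich triol at one of its two equivalent free positions; the acyl group deactivates the ring against a second acylation.

Step 2
Reactants: 3 2-methyl-1-(2,4,6-trihydroxy-3-methylphenyl)propan-1-one; 4 1-bromo-3-methylbut-2-ene (prenyl bromide)
Product: 5 2-methyl-1-[2,4,6-trihydroxy-3-methyl-5-(3-methylbut-2-en-1-yl)phenyl]propan-1-one
Conditions: KOH (1.1 equiv), H2O, 0 °C → rt, 4 (1.0 equiv)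
Reagents that add atoms: none
Why: C-alkylation of the ambident phenolate (favoured in water) at the only unsubstituted ring carbon, followed by re-aromatisation (electrophilic aromatic C-prenylation).

Step 3
Reactants: 6 2,3-dibromoprop-1-ene; 7 (2-methylprop-1-en-1-yl)magnesium bromide
Product: 8 2-bromo-5-methylhexa-1,4-diene
Conditions: CuBr·SMe2 (5 mol %), THF, −20 → 0 °C
Reagents that add atoms: none
Why: Copper-catalysed allylic substitution of the allylic bromide by the vinyl Grignard reagent (SN2 and SN2′ give the same product), the vinylic C–Br bond staying intact.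

Step 4
Reactants: 8 2-bromo-5-methylhexa-1,4-diene; 9 propan-2-one (acetone)
Product: 12 methyl 2,6-dimethyl-3-methylidenehept-5-en-2-yl carbonate, via vinylmagnesium bromide 10 (not isolated), via magnesium tert-alkoxide 11 (not isolated)
Conditions: Mg, THF, 45 °C; 9, 0 °C; ClCO2Me, 0 °C → rt
Reagents that add atoms: methyl chloroformate COC(Cl)=O
Why: Grignard formation from the vinyl bromide, 1,2-addition to acetone and O-acylation of the tertiary alkoxide in the same flask give the tertiary allylic carbonate.

Step 5
Reactants: 5 2-methyl-1-[2,4,6-trihydroxy-3-methyl-5-(3-methylbut-2-en-1-yl)phenyl]propan-1-one; 12 methyl 2,6-dimethyl-3-methylidenehept-5-en-2-yl carbonate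
Product: 13 (4S)-3,5-dihydroxy-4-methyl-6-(3-methylbut-2-en-1-yl)-4-[5-methyl-2-(propan-2-ylidene)hex-4-en-1-yl]-2-(2-methylpropanoyl)cyclohexa-2,5-dien-1-one
Conditions: Pd2(dba)3·CHCl3 (2.5 mol %), (R,R)-DACH-phenyl Trost ligand (7.5 mol %), CH2Cl2, 0 °C → rt
Reagents that add atoms: none
Why: Tsuji–Trost asymmetric allylic alkylation (catalytic asymmetric allylic dearomatisation): the carbonate ionises to a 1,1-dimethyl-2-alkyl π-allyl palladium complex that is attacked at its CH2 terminus by the less hindered, methyl-bearing ring carbon, the chiral ligand pocket choosing the enantiotopic face and so setting the quaternary stereocentre (C5 of the target; the sense of induction must be confirmed and the ligand antipode used if needed), while the tetrasubstituted alkene of 13 should not be re-ionised by zerovalent palladium.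

Step 6
Reactants: 13 (4S)-3,5-dihydroxy-4-methyl-6-(3-methylbut-2-en-1-yl)-4-[5-methyl-2-(propan-2-ylidene)hex-4-en-1-yl]-2-(2-methylpropanoyl)cyclohexa-2,5-dien-1-one
Product: 14 (1R,5R,7R)-4-hydroxy-5,8,8-trimethyl-1,7-bis(3-methylbut-2-en-1-yl)-3-(2-methylpropanoyl)bicyclo[3.3.1]non-3-ene-2,9-dione
Conditions: (CF3)2CHOH (0.02 M), 50 °C, no added acid
Reagents that add atoms: none
Why: Proposed new method: the acidic enol O9–H/C1=C9 and the electron-rich tetrasubstituted alkene of 13 sit in a six-membered ene-type array (H–O9–C9=C1···C8=C7, braced by the C5–C6 tether), so proton transfer to C7 and capture of the developing tertiary C8 cation by C1 close ring B in an intramolecular enol–ene (Conia-ene-type, proton-initiated cation–olefin) cycloisomerisation; C1 is fixed because the bridge can only close on the face of ring A that carries C6, and C7 is set because the proton arrives either from the O9/C9 side (syn, boat-like ene array) or, if delivered externally, anti to C1 through a chair (Stork–Eschenmoser), both of which place H7 exo (towards C9) and the prenyl group endo (towards the C2–C4 bridge); closest known reaction types are the Conia-ene cyclisation of 1,3-dicarbonyl enols onto alkenes and the acid-mediated cationic cyclisation of dearomatised acylphloroglucinols to bicyclo[3.3.1]nonanetriones.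

## Compound list

1 | 2-methylbenzene-1,3,5-triol (2-methylphloroglucinol) | Cc1c(O)cc(O)cc1O | starting material
2 | 2-methylpropanoyl chloride (isobutyryl chloride) | CC(C)C(Cl)=O | starting material
3 | 2-methyl-1-(2,4,6-trihydroxy-3-methylphenyl)propan-1-one | CC(C)C(=O)c1c(O)cc(O)c(C)c1O | intermediate
4 | 1-bromo-3-methylbut-2-ene (prenyl bromide) | CC(C)=CCBr | starting material
5 | 2-methyl-1-[2,4,6-trihydroxy-3-methyl-5-(3-methylbut-2-en-1-yl)phenyl]propan-1-one | CC(C)C(=O)c1c(O)c(CC=C(C)C)c(O)c(C)c1O | intermediate
6 | 2,3-dibromoprop-1-ene | C=C(Br)CBr | starting material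
7 | (2-methylprop-1-en-1-yl)magnesium bromide | CC(C)=C[Mg]Br | starting material
8 | 2-bromo-5-methylhexa-1,4-diene | C=C(Br)CC=C(C)C | intermediate
9 | propan-2-one (acetone) | CC(C)=O | starting material
10 | (5-methylhexa-1,4-dien-2-yl)magnesium bromide | C=C([Mg]Br)CC=C(C)C | intermediate
11 | bromomagnesium 2,6-dimethyl-3-methylidenehept-5-en-2-olate | CC(C)=CCC(=C)C(C)(C)O[Mg]Br | intermediate
12 | methyl 2,6-dimethyl-3-methylidenehept-5-en-2-yl carbonate | COC(=O)OC(C)(C)C(=C)CC=C(C)C | intermediate
13 | (4S)-3,5-dihydroxy-4-methyl-6-(3-methylbut-2-en-1-yl)-4-[5-methyl-2-(propan-2-ylidene)hex-4-en-1-yl]-2-(2-methylpropanoyl)cyclohexa-2,5-dien-1-one (the quaternary carbon becomes C5 of 14) | C[C@@]1(CC(CC=C(C)C)=C(C)C)C(O)=C(C(=O)C(C)C)C(=O)C(CC=C(C)C)=C1O | intermediate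
14 | (1R,5R,7R)-4-hydroxy-5,8,8-trimethyl-1,7-bis(3-methylbut-2-en-1-yl)-3-(2-methylpropanoyl)bicyclo[3.3.1]non-3-ene-2,9-dione (C7 prenyl endo, facing the C2–C4 bridge; H7 on the C9 side) | CC(C)=CC[C@@H]1C[C@@]2(C)C(=O)[C@](CC=C(C)C)(C(=O)C(C(=O)C(C)C)=C2O)C1(C)C | target

## Step count and risks

Total step count: 6. Longest linear sequence: 4 steps (1 → 3 → 5 → 13 → 14; the branch 6 → 8 → 12 → 13 → 14 is equally long).

Three steps most likely to fail:

**Step 6 (ring B closure).** The cyclisation may not start below the temperature at which 13 begins to rearrange. It may end on oxygen (a pyran) or on C3 instead of C1. If a free C8 cation forms, it can lose and regain H7 and leak to the C7 epimer, which is probably the easier one to form. The fallback sets out from 5 and comes back at 14. (S)-Lavandulol F1 (bought) is turned with (CF3SO2)2O and 2,6-lutidine (CH2Cl2, −78 °C) into (S)-lavandulyl trifluoromethanesulfonate F2. F2 C-alkylates the lithium salt of 5 (LiN(SiMe3)2, THF, −78 → 0 °C) at the methyl-bearing carbon to give the dearomatised lavandulyl triketone F3 and its C4 epimer F4 (about 1:1, separated by chromatography). F3 already carries the C7 stereocentre. Protonation of its isopropenyl group (the same (CF3)2CHOH conditions, or HCO2H at rt) gives the same C8 cation and closes ring B stereospecifically to 14.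

**Step 5 (asymmetric allylic dearomatisation).** The ee may be modest, and attack at the prenyl-bearing carbon or at oxygen may compete. The fallback sets out from 5 (with 12) and comes back at 13. Achiral Pd(PPh3)4 in THF gives the racemic triketone F5. Its enantiomers are separated on a chiral stationary phase, and the (4S) enantiomer is 13.

**Step 2 (mono-C-prenylation).** Over-alkylation at the methyl-bearing carbon (dearomatised by-products) and O-prenylation can lower the yield. The fallback sets out from 3 and comes back at 5. It is a Friedel–Crafts prenylation with 2-methylbut-3-en-2-ol and BF3·OEt2 in dioxane at rt, which targets the free ring CH under non-basic conditions. It makes no new compound (F0).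

Further compounds
F1 | step 6 | (2S)-5-methyl-2-(prop-1-en-2-yl)hex-4-en-1-ol ((S)-lavandulol, bought) | CC(C)=CC[C@@H](C(C)=C)CO
F2 | step 6 | (2S)-5-methyl-2-(prop-1-en-2-yl)hex-4-en-1-yl trifluoromethanesulfonate | CC(C)=CC[C@@H](C(C)=C)COS(=O)(=O)C(F)(F)F
F3 | step 6 | (4S)-3,5-dihydroxy-4-methyl-6-(3-methylbut-2-en-1-yl)-4-[(2R)-5-methyl-2-(prop-1-en-2-yl)hex-4-en-1-yl]-2-(2-methylpropanoyl)cyclohexa-2,5-dien-1-one | C[C@@]1(C[C@@H](CC=C(C)C)C(C)=C)C(O)=C(C(=O)C(C)C)C(=O)C(CC=C(C)C)=C1O
F4 | step 6 | (4R)-3,5-dihydroxy-4-methyl-6-(3-methylbut-2-en-1-yl)-4-[(2R)-5-methyl-2-(prop-1-en-2-yl)hex-4-en-1-yl]-2-(2-methylpropanoyl)cyclohexa-2,5-dien-1-one | C[C@]1(C[C@@H](CC=C(C)C)C(C)=C)C(O)=C(C(=O)C(C)C)C(=O)C(CC=C(C)C)=C1O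
F5 | step 5 | racemic 3,5-dihydroxy-4-methyl-6-(3-methylbut-2-en-1-yl)-4-[5-methyl-2-(propan-2-ylidene)hex-4-en-1-yl]-2-(2-methylpropanoyl)cyclohexa-2,5-dien-1-one | CC1(CC(CC=C(C)C)=C(C)C)C(O)=C(C(=O)C(C)C)C(=O)C(CC=C(C)C)=C1O
F0 | step 2 | none | none
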